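The charge is conserved: in the zeta run, which is the asked flask followed so far, solid substrate, target and whatever else has formed always sum to the whole charge. The target at 30 min is therefore the charge minus what has gone elsewhere.

| setting | zeta | flask |
|---|---|---|
| solid substrate | 5.0 × 10⁻⁴ M | 5.0 × 10⁻⁴ M |
| free catalyst | 10 µM | 10 µM |
| remark | the very flask that is asked about, followed so far |  |
| time |  | 30 min |

zeta run (percent of the solid substrate charged)

| time / min | target / % | solid substrate / % |
|---|---|---|
| 0.667 | 2.8 | 72.5 |
| 2.00 | 20.3 | 44.6 |
| 3.00 | 33.2 | 28.6 |
| 5.00 | 60.5 | 0.4 |
| 8.00 | 84.6 | 0.1 |
| 10.0 | 89.8 | 0 |
| 12.0 | 92.3 | 0.6 |

(readings scatter by 0.5 percentage points)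

- solid, in amounts per volume of the solution: solid substrate
- at the start none of the solid substrate is in solution

1. the target standing at 30 min, as a percentage of the solid substrate charged
2. the change that raises the amount of target at 30 min, in percent of the solid substrate charged most ("none" if none brings more than 2 percentage points) (ochre / green / red / none)
3. amount of target at 30 min, in percent of the solid substrate charged, after ochre

- ochre: doubling the amount of free catalyst, all else as stated
- green: doubling the dissolution coefficient of the solid substrate, all else as stated
- red: doubling the solubility of the solid substrate, all else as stated

Which numbers must be known well? The solid readings do not enter this reckoning, which reads the target gains from 8.00 min on, when the solid reading stands at 0.1%. The two-minute gains of target, 5.2 percentage points and then 2.5 points, read as shrinking by a ratio of 0.481 per step, so a geometric tail puts 0.0032 points still to come after 30 min, less than the scatter of a reading, and the time needs little care.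

That tail puts the ceiling of target at 94.6%, but 0.5 points more on the last reading lifts it to 96.9%, so the last reading weighs more than the time and has to be known well.

This reckoning carries the shortfall S, the part of the charge that the ceiling leaves out (the lost selectivity), here 5.4 points. Taken as a side loss that runs without catalyst, S is reckoned here to fall in inverse proportion to free catalyst, the other charges held, which gives 97.3% after ochre. Green and red leave the catalyst as charged, so this reckoning names ochre.

The forecast gives 95%, ochre and 97.5% after ochre, against 94.6% and 97.3% in this reckoning: “Ochre is the best bet, though not certain.”

The flask gives 93.4%, with ochre best and 97.3% after ochre, so the forecast stands. At 30.0 min the self-condensation product holds 6.58% of the charge, each counted as two starting material, which with the target makes up the whole. For the forecast to fail, the charge of free catalyst would have to move: with it at 5.96 µM or 29.4 µM, all else held, the target at 30 min has moved by 5 points. Under ochre, S reckons to 2.7 points; the ochre flask falls short of the charge by 2.7 points.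

    starting material + free catalyst ⇌ catalyst intermediate A (K = 2000 M⁻¹, k = 2480 M⁻¹ s⁻¹)
    catalyst intermediate A → catalyst intermediate B (k = 0.645 s⁻¹)
    catalyst intermediate B → free catalyst + target (k = 1.79 s⁻¹)
    solid substrate ⇌ starting material, rate k4*(cs4 - [starting material]) while solid is left; crystals form when [starting material] > cs4 (solubility = 0.230 mM, k = 0.0223 s⁻¹)
    2 starting material → self-condensation product (k = 1.74 M⁻¹ s⁻¹)

In the neighbour flask with 2.5 × 10⁻⁵ M of free catalyst, S scales to 2.2 points, a target of 97.8%. The computed neighbour flask holds 98.0% of target.

The numbers in the tables are simulated for substances that don't exist; the scatter is artificial.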